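Putraflavone is disconnected at the O1–C8a bond of ring C in unit 1 (the 5-hydroxy-7-methoxyflavone half). In ring A of that unit the oxygens on C8a and C5 both lie ortho to C4a, which carries the C4 carbonyl, so ring A can enter as a 2,6-difluoro-4-methoxybenzoyl group. Heating the derived 1,3-diketone with base lets the enolate oxygen displace one of two equivalent ortho fluorines, closing ring C in one operation; the surviving C5 fluorine is later exchanged for oxygen. The precursor is a 1-(2,6-difluoro-4-methoxyphenyl)-3-arylpropane-1,3-dione whose aryl group is ring B, already bonded through C3' to C8 of benzyl-protected unit 2 (acacetin).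

Key step: step 8

Remarks on the chemistry
- Unit 1 is the 5-hydroxy-7-methoxyflavone (ring B positions primed); unit 2 is the acacetin half, bonded through its C8 to C3' of unit 1.
- The C7 methoxy group is carried in on the acylating agent instead of a third fluorine, because a fluorine para and a fluorine ortho to the carbonyl cannot be relied upon to exchange with alkoxides in a fixed order; the ring closure and the bond it forms are unchanged.
- 2,6-Difluoro-4-methoxybenzoic acid is taken as a commercial starting material.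
- The biaryl axis between C8 of unit 2 and C3' of unit 1 is not defined in the target and is not controlled.

Step 1
Reactants: 1 acacetin
Product: 2 5,7-di-O-benzylacacetin [5,7-bis(benzyloxy)-2-(4-methoxyphenyl)-4H-chromen-4-one]
Conditions: BnBr (3 equiv), K2CO3, DMF, 70 °C
Reagents that add atoms: benzyl bromide, BrCc1ccccc1
Why: Williamson ether synthesis; with excess benzyl bromide and carbonate in warm DMF the hydrogen-bonded 5-OH should be alkylated as well as the 7-OH.

Step 2
Reactants: 2 5,7-di-O-benzylacacetin
Product: 3 5,7-di-O-benzyl-8-iodoacacetin [5,7-bis(benzyloxy)-8-iodo-2-(4-methoxyphenyl)-4H-chromen-4-one]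
Conditions: I2, CF3CO2Ag, CH2Cl2, rt, dark
Reagents that add atoms: iodine, [I][I]
Why: Electrophilic aromatic iodination by the hypoiodite formed from I2 and the silver salt should occur at C8 (ortho to O1 and the C7 ether, para to the C5 ether), the site known to be preferred in flavones whose 5-oxygen is alkylated, while the anisyl ring is deactivated by the pyranone.

Step 3
Reactants: 4 3'-bromo-4'-hydroxyacetophenone
Product: 5 4'-benzyloxy-3'-bromoacetophenone [1-(4-(benzyloxy)-3-bromophenyl)ethan-1-one]
Conditions: BnBr, K2CO3, acetone, reflux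
Reagents that add atoms: benzyl bromide, BrCc1ccccc1
Why: Williamson ether synthesis of an acidic para-acyl phenol, which should proceed cleanly without touching the methyl ketone.

Step 4
Reactants: 5 4'-benzyloxy-3'-bromoacetophenone
Product: 6 4'-benzyloxy-3'-(pinacolboryl)acetophenone [1-(4-(benzyloxy)-3-(4,4,5,5-tetramethyl-1,3,2-dioxaborolan-2-yl)phenyl)ethan-1-one]
Conditions: B2pin2, PdCl2(dppf) (3 mol%), KOAc, 1,4-dioxane, 90 °C
Reagents that add atoms: bis(pinacolato)diboron, CC1(C)OB(OC1(C)C)B1OC(C)(C)C(C)(C)O1
Why: Miyaura borylation of an aryl bromide; the weak acetate base should leave the enolisable ketone and the product boronate untouched.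

Step 5
Reactants: 3 5,7-di-O-benzyl-8-iodoacacetin; 6 4'-benzyloxy-3'-(pinacolboryl)acetophenone
Product: 7 8-(5-acetyl-2-(benzyloxy)phenyl)-5,7-bis(benzyloxy)-2-(4-methoxyphenyl)-4H-chromen-4-one
Conditions: Pd(OAc)2 (5 mol%), SPhos (10 mol%), K3PO4, toluene–H2O, 90 °C
Reagents that add atoms: none
Why: Suzuki–Miyaura coupling; the bulky, electron-rich biarylphosphine should allow formation of the tri-ortho-substituted biaryl bond between C8 of unit 2 and C3' of ring B, and ketone, pyranone and benzyl ethers are inert to aqueous phosphate.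

Step 6
Reactants: 8 2,6-difluoro-4-methoxybenzoic acid
Product: 9 2,6-difluoro-4-methoxybenzoyl chloride
Conditions: (COCl)2, DMF (cat.), CH2Cl2, 0 °C → rt; evaporate and use crude
Reagents that add atoms: oxalyl chloride, O=C(Cl)C(=O)Cl
Why: Standard acid chloride formation through the catalytic chloroiminium (Vilsmeier-type) species, with only gaseous co-products.

Step 7
Reactants: 7 8-(5-acetyl-2-(benzyloxy)phenyl)-5,7-bis(benzyloxy)-2-(4-methoxyphenyl)-4H-chromen-4-one; 9 2,6-difluoro-4-methoxybenzoyl chloride
Product: 11 1-(2,6-difluoro-4-methoxyphenyl)-3-[4-(benzyloxy)-3-(5,7-di-O-benzylacacetin-8-yl)phenyl]propane-1,3-dione, via lithium enolate 10 (not isolated)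
Conditions: LiN(SiMe3)2 (2.2 equiv), THF, −78 °C; then 9, −78 → 0 °C; dilute aq. HCl work-up
Reagents that add atoms: none
Why: C-acylation of a preformed ketone lithium enolate by an aroyl chloride (crossed Claisen-type) should give the 1,3-diketone, the second equivalent of amide base deprotonating the more acidic product as it forms and so suppressing double acylation.

Step 8
Reactants: 11 1-(2,6-difluoro-4-methoxyphenyl)-3-[4-(benzyloxy)-3-(5,7-di-O-benzylacacetin-8-yl)phenyl]propane-1,3-dione
Product: 12 8-[2-(benzyloxy)-5-(5-fluoro-7-methoxy-4-oxo-4H-chromen-2-yl)phenyl]-5,7-bis(benzyloxy)-2-(4-methoxyphenyl)-4H-chromen-4-one (tri-O-benzyl biflavone with fluorine at C5 of unit 1)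
Conditions: K2CO3 (3 equiv), dry DMF, 90 °C
Reagents that add atoms: none
Why: K2CO3 converts the diketone into its enolate, whose oxygen on the ring B side adds to C8a (a C–F carbon ortho to the aryl ketone) to give a Meisenheimer adduct with the charge delocalised onto C4a and the C4 carbonyl, and loss of fluoride restores aromaticity (addition–elimination SNAr). The closest known reaction type is the base-mediated cyclisation of 1-(2-fluoroaryl)-1,3-diketones to chromones and flavones. Ring C closes as a six-membered ring by attack on an sp2 arene carbon; counted as 6-exo-trig (charge towards C8) or 6-endo-trig (charge towards C4a and C4=O), it is a favoured mode either way. No stereocentre is formed. The step needs O- rather than C-attack and one regiochemical outcome: attack through the central carbon or the other oxygen would give a four-membered ring, the two ortho fluorines are equivalent by symmetry, and no para fluorine is present for intermolecular displacement. The fluorine left on C5 is less activated once the aryl ketone has become a vinylogous ester, so the product should not react further under carbonate.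

Step 9
Reactants: 12 tri-O-benzyl biflavone with fluorine at C5 of unit 1
Product: 13 tetra-O-benzylputraflavone [8-[2-(benzyloxy)-5-(5-(benzyloxy)-7-methoxy-4-oxo-4H-chromen-2-yl)phenyl]-5,7-bis(benzyloxy)-2-(4-methoxyphenyl)-4H-chromen-4-one]
Conditions: BnOH (2 equiv), NaH (1.8 equiv), THF, 0 °C; then 12, THF–DMF, rt → 50 °C
Reagents that add atoms: benzyl alcohol, OCc1ccccc1
Why: SNAr by benzyl alkoxide at C5, the only remaining C–F carbon, which is ortho to C4a and activated by the C4 carbonyl, with the sodium ion able to bridge the carbonyl oxygen and the incoming alkoxide; the aryl ethers elsewhere are inert to alkoxide.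

Step 10
Reactants: 13 tetra-O-benzylputraflavone
Product: 14 putraflavone
Conditions: H2 (1 atm), Pd/C (10% palladium on carbon), THF–MeOH, rt
Reagents that add atoms: none
Why: Catalytic hydrogenolysis should cleave the four benzylic C–O bonds, while the two methyl ethers, the biaryl bond and the conjugated C2=C3 bonds of both pyranone rings are not expected to react at ambient pressure and temperature.

Compound list
1 | acacetin | COc1ccc(-c2cc(=O)c3c(O)cc(O)cc3o2)cc1 | starting material
2 | 5,7-di-O-benzylacacetin | COc1ccc(-c2cc(=O)c3c(OCc4ccccc4)cc(OCc4ccccc4)cc3o2)cc1 | intermediate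
3 | 5,7-di-O-benzyl-8-iodoacacetin | COc1ccc(-c2cc(=O)c3c(OCc4ccccc4)cc(OCc4ccccc4)c(I)c3o2)cc1 | intermediate
4 | 3'-bromo-4'-hydroxyacetophenone | CC(=O)c1ccc(O)c(Br)c1 | starting material
5 | 4'-benzyloxy-3'-bromoacetophenone | CC(=O)c1ccc(OCc2ccccc2)c(Br)c1 | intermediate
6 | 4'-benzyloxy-3'-(4,4,5,5-tetramethyl-1,3,2-dioxaborolan-2-yl)acetophenone | CC(=O)c1ccc(OCc2ccccc2)c(B2OC(C)(C)C(C)(C)O2)c1 | intermediate
7 | 8-(5-acetyl-2-(benzyloxy)phenyl)-5,7-bis(benzyloxy)-2-(4-methoxyphenyl)-4H-chromen-4-one | CC(=O)c1ccc(OCc2ccccc2)c(-c2c(OCc3ccccc3)cc(OCc3ccccc3)c3c(=O)cc(-c4ccc(OC)cc4)oc23)c1 | intermediate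
8 | 2,6-difluoro-4-methoxybenzoic acid | COc1cc(F)c(C(=O)O)c(F)c1 | starting material
9 | 2,6-difluoro-4-methoxybenzoyl chloride | COc1cc(F)c(C(=O)Cl)c(F)c1 | intermediate
10 | lithium enolate of ketone 7 | C=C(O[Li])c1ccc(OCc2ccccc2)c(-c2c(OCc3ccccc3)cc(OCc3ccccc3)c3c(=O)cc(-c4ccc(OC)cc4)oc23)c1 | intermediate (not isolated)
11 | 1-(2,6-difluoro-4-methoxyphenyl)-3-[4-(benzyloxy)-3-(5,7-di-O-benzylacacetin-8-yl)phenyl]propane-1,3-dione | COc1cc(F)c(C(=O)CC(=O)c2ccc(OCc3ccccc3)c(-c3c(OCc4ccccc4)cc(OCc4ccccc4)c4c(=O)cc(-c5ccc(OC)cc5)oc34)c2)c(F)c1 | intermediate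
12 | 8-[2-(benzyloxy)-5-(5-fluoro-7-methoxy-4-oxo-4H-chromen-2-yl)phenyl]-5,7-bis(benzyloxy)-2-(4-methoxyphenyl)-4H-chromen-4-one | COc1ccc(-c2cc(=O)c3c(OCc4ccccc4)cc(OCc4ccccc4)c(-c4cc(-c5cc(=O)c6c(F)cc(OC)cc6o5)ccc4OCc4ccccc4)c3o2)cc1 | intermediate
13 | tetra-O-benzylputraflavone | COc1ccc(-c2cc(=O)c3c(OCc4ccccc4)cc(OCc4ccccc4)c(-c4cc(-c5cc(=O)c6c(OCc7ccccc7)cc(OC)cc6o5)ccc4OCc4ccccc4)c3o2)cc1 | intermediate
14 | putraflavone | COc1ccc(-c2cc(=O)c3c(O)cc(O)c(-c4cc(-c5cc(=O)c6c(O)cc(OC)cc6o5)ccc4O)c3o2)cc1 | target

Total step count: 10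
Longest linear sequence: 7 steps (1 → 2 → 3 → 7 → 11 → 12 → 13 → 14; the arm from 4 through 5 and 6 is equally long)

Steps most likely to fail

1. Step 8 (ring closure). The potassium diketonate may rest in a chelated U-shaped form in which the enolate oxygen points away from the fluoroarene, and the 4-methoxy group lowers the electrophilicity of the ring. Closure could then be slow enough for retro-Claisen cleavage by traces of water, or intermolecular fluoride displacement, to compete. The fallback abandons the late aryl–oxygen closure and builds ring C of unit 1 before the biaryl bond; it sets out from iodide 3 and comes back at 14. Claisen–Schmidt condensation of commercial 2'-hydroxy-4',6'-dimethoxyacetophenone with commercial 4-(benzyloxy)-3-bromobenzaldehyde (KOH, EtOH, rt) should give the chalcone (E)-3-[4-(benzyloxy)-3-bromophenyl]-1-(2-hydroxy-4,6-dimethoxyphenyl)prop-2-en-1-one F1. Oxidative cyclisation (I2 cat., DMSO, 130 °C) should give 2-[4-(benzyloxy)-3-bromophenyl]-5,7-dimethoxy-4H-chromen-4-one F2. Miyaura borylation (B2pin2, PdCl2(dppf), KOAc, dioxane) should give the pinacol boronate of that flavone F3. Suzuki–Miyaura coupling of F3 with 3 under the conditions of step 5 should give tri-O-benzyl-5-O-methylputraflavone F4. BCl3 with pentamethylbenzene (CH2Cl2, −78 °C → rt) should then remove the three benzyl ethers and, by chelation to the C4 carbonyl, the 5-O-methyl group only, giving 14.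

2. Step 9 (fluorine–oxygen exchange at C5). Substitution may be slow, because the carbonyl is now part of a pyranone and ring A carries two oxygen donors, and the hard alkoxide may instead add to C2 and open the pyranone ring. The fallback replaces the alkoxide by a weakly basic alpha-effect hydroxide surrogate and makes no benzyl ether at C5; it sets out from 12 and comes back at 14. Heating 12 with (E)-benzaldoxime and K2CO3 in DMSO at 70 °C should give the O-aryl oxime ether of benzaldehyde at C5 of unit 1 F5 (not isolated). This should fragment under the same base to benzonitrile and the 5-phenoxide, which is inert to further attack, giving after acidification the tri-O-benzylputraflavone with free 5-OH in unit 1 F6. Hydrogenolysis as in step 10 should then give 14.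

3. Step 5 (biaryl coupling). Transmetalation at the tri-ortho-substituted axis may be slow, so that protodeboronation of 6 and reductive loss of iodine from 3 take over. The fallback changes the organometallic partner to tin; it sets out from bromide 5 and comes back at 7. Stannylation of 5 (Bu3SnSnBu3, Pd(PPh3)4, toluene, 110 °C) should give 4'-benzyloxy-3'-(tributylstannyl)acetophenone F7. Copper-assisted Stille coupling of F7 with 3 (Pd(PPh3)4, CuI, CsF, DMF, 60 °C) should give 7.

Further compounds
F1 | step 8 | (E)-3-[4-(benzyloxy)-3-bromophenyl]-1-(2-hydroxy-4,6-dimethoxyphenyl)prop-2-en-1-one | COc1cc(O)c(C(=O)/C=C/c2ccc(OCc3ccccc3)c(Br)c2)c(OC)c1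
F2 | step 8 | 2-[4-(benzyloxy)-3-bromophenyl]-5,7-dimethoxy-4H-chromen-4-one | COc1cc(OC)c2c(=O)cc(-c3ccc(OCc4ccccc4)c(Br)c3)oc2c1
F3 | step 8 | 2-[4-(benzyloxy)-3-(4,4,5,5-tetramethyl-1,3,2-dioxaborolan-2-yl)phenyl]-5,7-dimethoxy-4H-chromen-4-one | COc1cc(OC)c2c(=O)cc(-c3ccc(OCc4ccccc4)c(B4OC(C)(C)C(C)(C)O4)c3)oc2c1
F4 | step 8 | tri-O-benzyl-5-O-methylputraflavone | COc1ccc(-c2cc(=O)c3c(OCc4ccccc4)cc(OCc4ccccc4)c(-c4cc(-c5cc(=O)c6c(OC)cc(OC)cc6o5)ccc4OCc4ccccc4)c3o2)cc1
F5 | step 9 | O-aryl (E)-benzaldoxime ether at C5 of unit 1 of the tri-O-benzyl biflavone (not isolated) | COc1ccc(-c2cc(=O)c3c(OCc4ccccc4)cc(OCc4ccccc4)c(-c4cc(-c5cc(=O)c6c(O/N=C/c7ccccc7)cc(OC)cc6o5)ccc4OCc4ccccc4)c3o2)cc1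
F6 | step 9 | tri-O-benzylputraflavone with free 5-OH in unit 1 | COc1ccc(-c2cc(=O)c3c(OCc4ccccc4)cc(OCc4ccccc4)c(-c4cc(-c5cc(=O)c6c(O)cc(OC)cc6o5)ccc4OCc4ccccc4)c3o2)cc1
F7 | step 5 | 4'-benzyloxy-3'-(tributylstannyl)acetophenone | CC(=O)c1ccc(OCc2ccccc2)c([Sn](CCCC)(CCCC)CCCC)c1
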